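## Retrosynthetic overview

1. Target ⇐ 4-methyl diosphenol 23 (exocyclic C4=C18 by selenoxide elimination) ⇐ acyloin from conjugate methylation and α-hydroxylation of the ring A enone left by the key step; C11=C12 is hydrogenated on the way.
2. Key disconnection C9–C10: an iron-hydride (MHAT) generated allylic radical at C9 closes ring B 6-exo onto one of the two diastereotopic enone arms of a 4,4-disubstituted cyclohexadienone, setting C5, C9 and C10 at once.
3. Diene precursor 17 ⇐ enyne cross-metathesis of homopropargylic acetate 12 with methyl (S)-3-methylpent-4-enoate 15 (from (R)-β-butyrolactone, fixes C13).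
4. 12 ⇐ dienone aldehyde 7 + enantiopure but-3-yn-2-yl mesylate (allenylindium addition fixes C8, Mitsunobu with AcOH fixes C7).
5. 7 ⇐ Robinson annulation of 2-methylpent-4-enal with methyl vinyl ketone, dehydrogenation, ozonolysis. Ring order: ring A first, ring B in the key step.

Convention: clerodane numbering throughout (ring A = C1–C5, C10; ring B = C5–C10; C17 = 8-Me, C18 = carbon on C4, C19 = 5-Me, C20 = 9-Me, C11–C16 = side chain, C15 = ester carbon); β is the face of the 5-methyl group; the target is taken as the enol tautomer drawn.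

## Route

Step 1
Reactants: 1 2-methylpent-4-enal (racemic); 2 but-3-en-2-one
Product: 4 rac-4-methyl-4-(prop-2-en-1-yl)cyclohex-2-en-1-one, via Michael adduct 3 (not isolated)
Conditions: H2SO4 (cat.), PhMe, 50 °C, then reflux (Dean–Stark)
Reagents that add atoms: none
Why: Acid-catalysed Michael addition of the aldehyde enol to the enone followed by intramolecular aldol condensation (Robinson annulation) builds ring A with the quaternary C5; the racemic centre is erased in step 2.

Step 2
Reactants: 4 rac-4-methyl-4-(prop-2-en-1-yl)cyclohex-2-en-1-one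
Product: 5 4-methyl-4-(prop-2-en-1-yl)cyclohexa-2,5-dien-1-one
Conditions: DDQ (1.5 equiv), dioxane, 100 °C
Reagents that add atoms: none
Why: DDQ dehydrogenation of a 4,4-disubstituted cyclohexenone (no aromatisation possible) gives the cross-conjugated dienone, which makes C5 prochiral with two enantiotopic enone arms.

Step 3
Reactants: 5 4-methyl-4-(prop-2-en-1-yl)cyclohexa-2,5-dien-1-one
Product: 7 2-(1-methyl-4-oxocyclohexa-2,5-dien-1-yl)acetaldehyde, via ozonide 6 (not isolated)
Conditions: O3 (1 equiv), CH2Cl2, −78 °C; then Me2S, −78 °C → 23 °C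
Reagents that add atoms: ozone, O=[O+][O-]
Why: Ozone attacks the electron-rich terminal alkene far faster than the electron-poor dienone C=C bonds, and reductive work-up of the ozonide (ozonolysis) gives the C7 aldehyde.

Step 4
Reactants: 8 but-3-yn-2-ol (enantiopure)
Product: 9 but-3-yn-2-yl methanesulfonate
Conditions: MsCl, Et3N, CH2Cl2, −78 °C → 0 °C
Reagents that add atoms: methanesulfonyl chloride, CS(=O)(=O)Cl
Why: O-Sulfonylation of the propargylic alcohol; the stereocentre is not touched.

Step 5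
Reactants: 7 2-(1-methyl-4-oxocyclohexa-2,5-dien-1-yl)acetaldehyde; 9 but-3-yn-2-yl methanesulfonate (the enantiomer that delivers the 2R,3S alcohol)
Product: 11 4-[(2R,3S)-2-hydroxy-3-methylpent-4-yn-1-yl]-4-methylcyclohexa-2,5-dien-1-one, via allenylindium reagent 10 (not isolated)
Conditions: Pd(dppf)Cl2 (5 mol %), InI (1.4 equiv), THF/HMPA (3:1), 23 °C
Reagents that add atoms: none
Why: Marshall propargylation: zerovalent palladium displaces the mesylate anti-SN2′, transmetalation gives the allenylindium (trivalent indium), and this adds to the aldehyde (not the dienone) through a closed SE2′ transition state, so C8 is set as S by the chosen mesylate enantiomer and C7 as R (anti adduct, minor syn isomer removed by chromatography).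

Step 6
Reactants: 11 4-[(2R,3S)-2-hydroxy-3-methylpent-4-yn-1-yl]-4-methylcyclohexa-2,5-dien-1-one
Product: 12 (2S,3S)-3-methyl-1-(1-methyl-4-oxocyclohexa-2,5-dien-1-yl)pent-4-yn-2-yl acetate
Conditions: PPh3, DIAD, AcOH, PhMe, 0 °C → 23 °C
Reagents that add atoms: acetic acid, CC(=O)O
Why: Mitsunobu reaction: acetate displaces the alkoxyphosphonium by SN2 with inversion (7R → 7S), giving the 7-OAc/8-Me relationship that is trans on ring B and installing the acetate of the target in the same operation.

Step 7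
Reactants: 13 (R)-4-methyloxetan-2-one
Product: 15 methyl (S)-3-methylpent-4-enoate, via bromomagnesium carboxylate 14 (not isolated)
Conditions: CH2=CHMgBr (1.3 equiv), CuBr·SMe2 (10 mol %), THF/Me2S, −30 °C; then 3 M HCl in MeOH (excess), 23 °C
Reagents that add atoms: vinylmagnesium bromide, C=C[Mg]Br; methanol, CO
Why: Copper-catalysed Grignard opening of a β-lactone occurs by SN2 attack at the β-carbon (alkyl C–O cleavage) with inversion, (R) → (S), which is the C13 configuration of the target, and Fischer esterification in the acidic methanol quench gives the ester.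

Step 8
Reactants: 12 (2S,3S)-3-methyl-1-(1-methyl-4-oxocyclohexa-2,5-dien-1-yl)pent-4-yn-2-yl acetate; 15 methyl (S)-3-methylpent-4-enoate
Product: 17 methyl (3S,4E,7S,8S)-8-acetoxy-3,7-dimethyl-6-methylidene-9-(1-methyl-4-oxocyclohexa-2,5-dien-1-yl)non-4-enoate, via 2-substituted butadiene 16 (not isolated)
Conditions: second-generation Grubbs catalyst (10 mol %), ethylene (1 atm), 15 (3 equiv), CH2Cl2, 40 °C
Reagents that add atoms: ethylene, C=C
Why: Enyne cross-metathesis: ethylene turns the terminal alkyne into the 2-substituted butadiene, whose monosubstituted vinyl end then undergoes E-selective cross-metathesis with 15; the dienone and the 1,1-disubstituted alkene are inert and no stereocentre is touched.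

Step 9
Reactants: 17 methyl (3S,4E,7S,8S)-8-acetoxy-3,7-dimethyl-6-methylidene-9-(1-methyl-4-oxocyclohexa-2,5-dien-1-yl)non-4-enoate
Product: 18 methyl (11E,13S)-7β-acetoxy-2-oxo-18-nor-5β,10β-cleroda-3,11-dien-15-oate (cis-decalin; 8α-Me; 9α-Me; 9β-side chain; 10β-H)
Conditions: Fe(acac)3 (0.5 equiv), PhSiH3 (2.5 equiv), EtOH/(CH2OH)2 (5:1), 0.005 M, 60 °C
Reagents that add atoms: none
Why: Proposed new method: the iron hydride formed from Fe(acac)3 and PhSiH3 transfers a hydrogen atom to the terminal CH2 (C20) of the diene, the resulting C9/C12 allylic radical adds 6-exo through its tertiary end C9 to C10 of the dienone (the tether on C5 forces the cis ring fusion), and the α-keto radical is reduced and protonated; the closest known reaction is the iron-hydride MHAT-initiated intramolecular reductive olefin–enone (Giese) cyclization, extended here to a diene donor and a prochiral dienone; a chair transition state with 7-OAc and 8-Me equatorial selects one enone arm (sets C5 and C10), and allylic 1,3-strain between C8–H and the rigid C11=C12 unit, which cannot sit axial over the other enone arm, puts C11 equatorial and C20 axial (sets C9, C17 and C20 cis).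

Step 10
Reactants: 18 methyl (11E,13S)-7β-acetoxy-2-oxo-18-nor-5β,10β-cleroda-3,11-dien-15-oate
Product: 21 methyl (11E,13S)-7β-acetoxy-3-hydroxy-2-oxo-5β,10β-clerod-11-en-15-oate (C3/C4 epimers), via silyl enol ether 19 (not isolated), via α-silyloxy ketone 20 (not isolated)
Conditions: Me2CuLi (1.5 equiv), TMSCl (3 equiv), THF, −78 °C; crude enol ether: mCPBA (1.05 equiv), CH2Cl2, −20 °C; then 1 M HCl, THF, 0 °C
Reagents that add atoms: lithium dimethylcuprate, [Li+].C[Cu-]C; mCPBA, O=C(OO)c1cccc(Cl)c1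
Why: TMSCl-accelerated Gilman 1,4-addition delivers C18 to C4 and gives the C2–C3 silyl enol ether regiospecifically, and Rubottom oxidation (the enol ether is far more nucleophilic than the hindered C11=C12 alkene) puts oxygen on C3; the new C3 and C4 centres are destroyed in steps 12 and 13.

Step 11
Reactants: 21 methyl (11E,13S)-7β-acetoxy-3-hydroxy-2-oxo-5β,10β-clerod-11-en-15-oate
Product: 22 methyl (13R)-7β-acetoxy-3-hydroxy-2-oxo-5β,10β-clerodan-15-oate (C3/C4 epimers)
Conditions: H2 (3 atm), 10% Pd/C, EtOAc, 23 °C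
Reagents that add atoms: none
Why: Heterogeneous hydrogenation saturates the only C=C bond left (C11=C12) without touching ketone, esters or stereocentres; the C13 descriptor changes from S to R only through the priority change.

Step 12
Reactants: 22 methyl (13R)-7β-acetoxy-3-hydroxy-2-oxo-5β,10β-clerodan-15-oate
Product: 23 methyl (13R)-7β-acetoxy-3-hydroxy-2-oxo-5β,10β-clerod-3-en-15-oate (diosphenol)
Conditions: DMP (1.3 equiv), CH2Cl2, 23 °C
Reagents that add atoms: none
Why: Dess–Martin oxidation of the acyloin gives the 2,3-dione, which enolises toward the methyl-bearing C4 to the tetrasubstituted diosphenol and so removes the C3 and C4 stereocentres.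

Step 13
Reactants: 23 methyl (13R)-7β-acetoxy-3-hydroxy-2-oxo-5β,10β-clerod-3-en-15-oate
Product: 26 methyl (5S,7S,8S,9R,10R,13R)-7-acetoxy-2-hydroxy-3-oxocleroda-1,4(18)-dien-15-oate (CNP0180040.1), via 4-phenylselanyl dione 24 (not isolated), via selenoxide 25 (not isolated)
Conditions: PhSeCl (1.1 equiv), pyridine (1.2 equiv), CH2Cl2, 0 °C; then mCPBA (1.1 equiv), −78 °C → 23 °C
Reagents that add atoms: none
Why: α-Selenenylation of the diosphenol at its enol carbon C4, oxidation to the selenoxide and syn-elimination, which can only take a hydrogen from C18 because C5 is quaternary, give the exocyclic C4=C18 enone, and the 2,3-dione then enolises toward C1 to the target tautomer.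

## Compound list

1 | 2-methylpent-4-enal (racemic) | CC(CC=C)C=O | starting material
2 | but-3-en-2-one (methyl vinyl ketone) | CC(=O)C=C | starting material
3 | 2-methyl-2-(3-oxobutyl)pent-4-enal (racemic Michael adduct) | CC(=O)CCC(C)(CC=C)C=O | intermediate
4 | rac-4-methyl-4-(prop-2-en-1-yl)cyclohex-2-en-1-one | CC1(CC=C)C=CC(=O)CC1 | intermediate
5 | 4-methyl-4-(prop-2-en-1-yl)cyclohexa-2,5-dien-1-one (achiral) | CC1(CC=C)C=CC(=O)C=C1 | intermediate
6 | 4-methyl-4-[(1,2,4-trioxolan-3-yl)methyl]cyclohexa-2,5-dien-1-one (ozonide) | CC1(CC2OCOO2)C=CC(=O)C=C1 | intermediate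
7 | 2-(1-methyl-4-oxocyclohexa-2,5-dien-1-yl)acetaldehyde | CC1(CC=O)C=CC(=O)C=C1 | intermediate
8 | but-3-yn-2-ol (enantiopure; the structures do not show the hand of 8–10) | CC(O)C#C | starting material
9 | but-3-yn-2-yl methanesulfonate | CC(OS(C)(=O)=O)C#C | intermediate
10 | buta-1,2-dien-1-ylindium iodide methanesulfonate (trivalent indium) | CC([H])=C=C([H])[In](I)OS(C)(=O)=O | intermediate
11 | 4-[(2R,3S)-2-hydroxy-3-methylpent-4-yn-1-yl]-4-methylcyclohexa-2,5-dien-1-one | CC1(C=CC(=O)C=C1)C[C@@H](O)[C@@H](C)C#C | intermediate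
12 | (2S,3S)-3-methyl-1-(1-methyl-4-oxocyclohexa-2,5-dien-1-yl)pent-4-yn-2-yl acetate | CC1(C=CC(=O)C=C1)C[C@H](OC(C)=O)[C@@H](C)C#C | intermediate
13 | (R)-4-methyloxetan-2-one ((R)-β-butyrolactone) | C[C@@H]1CC(=O)O1 | starting material
14 | bromomagnesium (S)-3-methylpent-4-enoate | C=C[C@@H](C)CC(=O)O[Mg]Br | intermediate
15 | methyl (S)-3-methylpent-4-enoate | C=C[C@@H](C)CC(=O)OC | intermediate
16 | (2S,3S)-3-methyl-4-methylidene-1-(1-methyl-4-oxocyclohexa-2,5-dien-1-yl)hex-5-en-2-yl acetate | CC1(C=CC(=O)C=C1)C[C@H](OC(C)=O)[C@@H](C)C(=C)C=C | intermediate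
17 | methyl (3S,4E,7S,8S)-8-acetoxy-3,7-dimethyl-6-methylidene-9-(1-methyl-4-oxocyclohexa-2,5-dien-1-yl)non-4-enoate | CC1(C=CC(=O)C=C1)C[C@H](OC(C)=O)[C@@H](C)C(=C)/C=C/[C@@H](C)CC(=O)OC | intermediate
18 | methyl (11E,13S)-7β-acetoxy-2-oxo-18-nor-5β,10β-cleroda-3,11-dien-15-oate (cis-decalin; 8α-Me, 9α-Me, 10β-H) | C1=CC(=O)C[C@@H]2[C@@](C)(/C=C/[C@@H](C)CC(=O)OC)[C@H](C)[C@@H](OC(C)=O)C[C@]12C | intermediate
19 | methyl (11E,13S)-7β-acetoxy-2-trimethylsilyloxy-5β,10β-cleroda-2,11-dien-15-oate (C4 epimers) | CC1C=C(O[Si](C)(C)C)C[C@@H]2[C@@](C)(/C=C/[C@@H](C)CC(=O)OC)[C@H](C)[C@@H](OC(C)=O)C[C@]12C | intermediate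
20 | methyl (11E,13S)-7β-acetoxy-2-oxo-3-trimethylsilyloxy-5β,10β-clerod-11-en-15-oate (C3/C4 epimers) | CC1C(O[Si](C)(C)C)C(=O)C[C@@H]2[C@@](C)(/C=C/[C@@H](C)CC(=O)OC)[C@H](C)[C@@H](OC(C)=O)C[C@]12C | intermediate
21 | methyl (11E,13S)-7β-acetoxy-3-hydroxy-2-oxo-5β,10β-clerod-11-en-15-oate (C3/C4 epimers) | CC1C(O)C(=O)C[C@@H]2[C@@](C)(/C=C/[C@@H](C)CC(=O)OC)[C@H](C)[C@@H](OC(C)=O)C[C@]12C | intermediate
22 | methyl (13R)-7β-acetoxy-3-hydroxy-2-oxo-5β,10β-clerodan-15-oate (C3/C4 epimers) | CC1C(O)C(=O)C[C@@H]2[C@@](C)(CC[C@@H](C)CC(=O)OC)[C@H](C)[C@@H](OC(C)=O)C[C@]12C | intermediate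
23 | methyl (13R)-7β-acetoxy-3-hydroxy-2-oxo-5β,10β-clerod-3-en-15-oate (diosphenol) | CC1=C(O)C(=O)C[C@@H]2[C@@](C)(CC[C@@H](C)CC(=O)OC)[C@H](C)[C@@H](OC(C)=O)C[C@]12C | intermediate
24 | methyl (13R)-7β-acetoxy-2,3-dioxo-4-phenylselanyl-5β,10β-clerodan-15-oate (C4 epimers) | CC1([Se]c3ccccc3)C(=O)C(=O)C[C@@H]2[C@@](C)(CC[C@@H](C)CC(=O)OC)[C@H](C)[C@@H](OC(C)=O)C[C@]12C | intermediate
25 | methyl (13R)-7β-acetoxy-2,3-dioxo-4-phenylseleninyl-5β,10β-clerodan-15-oate (selenoxide) | CC1([Se](=O)c3ccccc3)C(=O)C(=O)C[C@@H]2[C@@](C)(CC[C@@H](C)CC(=O)OC)[C@H](C)[C@@H](OC(C)=O)C[C@]12C | intermediate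
26 | methyl (5S,7S,8S,9R,10R,13R)-7-acetoxy-2-hydroxy-3-oxocleroda-1,4(18)-dien-15-oate (5β-Me, 7β-OAc, 8α-Me, 9α-Me, 10β-H) | C=C1C(=O)C(O)=C[C@@H]2[C@@](C)(CC[C@@H](C)CC(=O)OC)[C@H](C)[C@@H](OC(C)=O)C[C@]12C | target

## Step count and risks

Total step count: 13. Longest linear sequence: 11 steps (1, 2, 3, 5, 6, 8, 9, 10, 11, 12, 13).

**Risk 1 — step 9 (key cyclization).** The allylic radical is stabilised and must form a quaternary centre next to the quaternary C5, so it may be reduced before it cyclizes or give poor control at C9. The fallback gives up the conjugated donor and cyclizes a non-stabilised tertiary radical. It sets out from 12: Markovnikov hydroiodination (TMSCl, NaI, H2O, MeCN) gives the 2-iodo-1-alkene F1. In parallel 15 is hydroborated with 9-BBN-H to the B-alkyl-9-BBN F2. B-alkyl Suzuki coupling of F1 with F2 (Pd(dppf)Cl2, Cs2CO3, DMF/THF/H2O) gives the 1,1-disubstituted alkene F3, which already carries the saturated side chain. Cyclization under the conditions of step 9 gives the saturated-chain cis-decalin enone F4. Me2CuLi/TMSCl, then mCPBA and HCl as in step 10, pass through the silyl enol ether F5 and the α-silyloxy ketone F6 and come back to the route at 22, so step 11 is no longer needed. The price is weaker control at C9, because the allylic-strain element is lost.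

**Risk 2 — step 13 (exocyclic dehydrogenation).** Selenenylation must occur at the hindered C4 next to the quaternary C5, and the product is a reactive cross-conjugated enone. The fallback replaces the selenium chemistry by a palladium-mediated dehydrosilylation. It sets out from 23: O-silylation (TMSCl, Et3N, CH2Cl2) gives the O-silyl diosphenol F11. Pd(OAc)2 (1.1 equiv, MeCN, 40 °C; Saegusa–Ito oxidation: palladation at C4, β-hydride elimination possible only toward C18) comes back to the route at 26.

**Risk 3 — step 6 (Mitsunobu inversion).** The carbinol is flanked by a branched propargylic carbon, so elimination or incomplete inversion may compete. The fallback makes the syn isomer directly through an open transition state. It sets out from 7: but-3-yn-2-ol F7 (the enantiomer that delivers F10) is mesylated to F8. Bu3SnLi with CuBr·SMe2 (THF, −78 °C) converts F8 anti-SN2′ into the allenylstannane F9. BF3·OEt2-promoted addition of F9 to 7 (CH2Cl2, −78 °C; anti-SE2′) gives the (2S,3S)-syn alcohol F10. Ac2O, pyridine and DMAP then come back to the route at 12.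

## Further compounds

F1 | step 9 | (2S,3R)-4-iodo-3-methyl-1-(1-methyl-4-oxocyclohexa-2,5-dien-1-yl)pent-4-en-2-yl acetate | CC1(C=CC(=O)C=C1)C[C@H](OC(C)=O)[C@@H](C)C(I)=C
F2 | step 9 | methyl (R)-5-(9-borabicyclo[3.3.1]nonan-9-yl)-3-methylpentanoate | COC(=O)C[C@H](C)CCB1C2CCCC1CCC2
F3 | step 9 | methyl (3R,7S,8S)-8-acetoxy-3,7-dimethyl-6-methylidene-9-(1-methyl-4-oxocyclohexa-2,5-dien-1-yl)nonanoate | CC1(C=CC(=O)C=C1)C[C@H](OC(C)=O)[C@@H](C)C(=C)CC[C@@H](C)CC(=O)OC
F4 | step 9 | methyl (13R)-7β-acetoxy-2-oxo-18-nor-5β,10β-clerod-3-en-15-oate | C1=CC(=O)C[C@@H]2[C@@](C)(CC[C@@H](C)CC(=O)OC)[C@H](C)[C@@H](OC(C)=O)C[C@]12C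
F5 | step 9 | methyl (13R)-7β-acetoxy-2-trimethylsilyloxy-5β,10β-clerod-2-en-15-oate (C4 epimers) | CC1C=C(O[Si](C)(C)C)C[C@@H]2[C@@](C)(CC[C@@H](C)CC(=O)OC)[C@H](C)[C@@H](OC(C)=O)C[C@]12C
F6 | step 9 | methyl (13R)-7β-acetoxy-2-oxo-3-trimethylsilyloxy-5β,10β-clerodan-15-oate (C3/C4 epimers) | CC1C(O[Si](C)(C)C)C(=O)C[C@@H]2[C@@](C)(CC[C@@H](C)CC(=O)OC)[C@H](C)[C@@H](OC(C)=O)C[C@]12C
F7 | step 6 | but-3-yn-2-ol (enantiopure like 8, with the enantiomer chosen separately for the stannane addition; the structures do not show the hand of F7–F9) | CC(O)C#C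
F8 | step 6 | but-3-yn-2-yl methanesulfonate (same constitution as 9, as the enantiomer obtained from F7) | CC(OS(C)(=O)=O)C#C
F9 | step 6 | tributyl(buta-1,2-dien-1-yl)stannane | CC([H])=C=C([H])[Sn](CCCC)(CCCC)CCCC
F10 | step 6 | 4-[(2S,3S)-2-hydroxy-3-methylpent-4-yn-1-yl]-4-methylcyclohexa-2,5-dien-1-one | CC1(C=CC(=O)C=C1)C[C@H](O)[C@@H](C)C#C
F11 | step 13 | methyl (13R)-7β-acetoxy-2-oxo-3-trimethylsilyloxy-5β,10β-clerod-3-en-15-oate | CC1=C(O[Si](C)(C)C)C(=O)C[C@@H]2[C@@](C)(CC[C@@H](C)CC(=O)OC)[C@H](C)[C@@H](OC(C)=O)C[C@]12C
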